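**Retrosynthetic overview**

- The tertiary allylic hydroperoxide is installed last, by cobalt-hydride radical hydroperoxidation of a terminal dienone. The dienone comes from a side-chain epoxy aldehyde and a five-carbon enyne (alkenylzinc addition, then oxidation).
- The quaternary side-chain epoxide comes from catalyst-controlled epoxidation of an α-branched enal, unmasked from a dimethyl acetal. The isovalerate comes from enolate hydroxylation and acylation of a cis-epoxy ketone.
- The ring epoxide, cis to the side chain, comes from a carvone-type enone by Luche reduction, hydroxyl-directed epoxidation and re-oxidation.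
- Key step: the only carbocycle is made by an enantioselective nickel-catalysed two-carbon ring expansion of a prochiral 3-alkenylcyclobutanone with propyne (C–C cleavage by β-carbon elimination). It sets the ring stereocentre that bears the side chain.
- The cyclobutanone comes from 3-oxocyclobutanecarboxylic acid and a bromoacrolein acetal by decarboxylative alkenylation. Ring order: cyclobutanone (bought) → cyclohexenone → ring oxirane → side-chain oxirane.

Assumption: 2-bromo-3,3-dimethoxyprop-1-ene (2-bromoacrolein dimethyl acetal) is taken as purchasable.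

**Step 1**
Reactants: 1 3-oxocyclobutane-1-carboxylic acid; 2 2-bromo-3,3-dimethoxyprop-1-ene
Product: 6 3-(3,3-dimethoxyprop-1-en-2-yl)cyclobutan-1-one, via N-hydroxyphthalimide ester 3 (not isolated), via alkenyllithium 4 (not isolated), via alkenylzinc chloride 5 (not isolated)
Conditions: 1, N-hydroxyphthalimide, i-PrN=C=N-i-Pr, DMAP (cat.), CH2Cl2, rt; 2, n-BuLi, THF, −78 °C, then ZnCl2; combine, Ni(acac)2 (10 mol %), 2,2′-bipyridine (10 mol %), THF/DMF, rt
Reagents that add atoms: none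
Why: Nickel-catalysed decarboxylative alkenylation (Negishi-type coupling of a redox-active ester): single-electron reduction of 3 releases CO2 and a cyclobutyl radical that nickel couples with the 1,1-disubstituted alkenylzinc 5, a reaction class that tolerates ketones; no stereocentre is formed, and 6 is achiral with two enantiotopic α-carbons.

**Step 2**
Reactants: 6 3-(3,3-dimethoxyprop-1-en-2-yl)cyclobutan-1-one; 7 propyne
Product: 8 (5R)-5-(3,3-dimethoxyprop-1-en-2-yl)-2-methylcyclohex-2-en-1-one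
Conditions: Ni(cod)2 (10 mol %), enantiopure ANIPE·HCl (12 mol %; N,N′-bis[2,6-bis(1-phenylethyl)-4-methylphenyl]acenaphthoimidazolium chloride), KOt-Bu (12 mol %), propyne (3 equiv, slow addition), toluene, 40 °C
Reagents that add atoms: none
Why: Proposed new method: zerovalent nickel with a bulky C2-symmetric chiral carbene should undergo hetero-oxidative cyclisation of the strained ketone with propyne (ligand bulk keeps the alkyne hydrogen next to nickel, so the methyl-bearing carbon bonds to the carbonyl carbon), then irreversible, strain-releasing β-carbon elimination of one of the two enantiotopic ring C–C bonds, which is the step that fixes the (5R) centre, and finally C(sp3)–C(sp2) reductive elimination to the 2-methylcyclohexenone; the closest known chemistry is the racemic nickel-catalysed [4+2] insertion of internal alkynes into cyclobutanones, its enantioselective intramolecular alkene variants, and ligand-size regiocontrol in nickel–carbene alkyne/aldehyde couplings, whereas an intermolecular, enantioselective, regiocontrolled insertion of a terminal alkyne is not yet described (the ligand antipode that gives 5R has to be found by experiment).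

**Step 3**
Reactants: 8 (5R)-5-(3,3-dimethoxyprop-1-en-2-yl)-2-methylcyclohex-2-en-1-one
Product: 9 (1R,5R)-5-(3,3-dimethoxyprop-1-en-2-yl)-2-methylcyclohex-2-en-1-ol
Conditions: NaBH4, CeCl3·7H2O, MeOH, −78 °C
Reagents that add atoms: none
Why: Luche 1,2-reduction: hydride attacks the enone carbonyl axially, anti to the pseudo-equatorial C5 substituent (as carvone gives cis-carveol), so the carbinol is set (R), cis to the side chain, and the dimethyl acetal is inert in methanol.

**Step 4**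
Reactants: 9 (1R,5R)-5-(3,3-dimethoxyprop-1-en-2-yl)-2-methylcyclohex-2-en-1-ol
Product: 10 (1R,2R,4S,6S)-4-(3,3-dimethoxyprop-1-en-2-yl)-1-methyl-7-oxabicyclo[4.1.0]heptan-2-ol
Conditions: VO(acac)2 (2 mol %), t-BuOOH (1.5 equiv), CH2Cl2, 0 °C → rt
Reagents that add atoms: tert-butyl hydroperoxide, CC(C)(C)OO
Why: Vanadium-catalysed hydroxyl-directed epoxidation: the allylic vanadate delivers oxygen syn to the hydroxyl, which puts the ring epoxide cis to the side chain (the relationship that a Weitz–Scheffer epoxidation of 8 would not give) and leaves the unactivated side-chain alkene alone.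

**Step 5**
Reactants: 10 (1R,2R,4S,6S)-4-(3,3-dimethoxyprop-1-en-2-yl)-1-methyl-7-oxabicyclo[4.1.0]heptan-2-ol
Product: 11 (1S,4R,6S)-4-(3,3-dimethoxyprop-1-en-2-yl)-1-methyl-7-oxabicyclo[4.1.0]heptan-2-one
Conditions: (n-Pr4N)RuO4 (5 mol %), N-methylmorpholine N-oxide, 4 Å MS, CH2Cl2, rt
Reagents that add atoms: none
Why: Ley–Griffith oxidation of the secondary epoxy alcohol under neutral conditions gives the cis-epoxy ketone without touching the epoxide, the acetal or any stereocentre.

**Step 6**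
Reactants: 11 (1S,4R,6S)-4-(3,3-dimethoxyprop-1-en-2-yl)-1-methyl-7-oxabicyclo[4.1.0]heptan-2-one; 12 3-methylbutanoyl chloride
Product: 15 [(1S,3S,4S,6S)-4-(3,3-dimethoxyprop-1-en-2-yl)-1-methyl-2-oxo-7-oxabicyclo[4.1.0]heptan-3-yl] 3-methylbutanoate, via potassium enolate 13 (not isolated), via potassium alkoxide 14 (not isolated)
Conditions: KN(SiMe3)2 (1.1 equiv), THF, −78 °C; 2-(phenylsulfonyl)-3-phenyloxaziridine (1.3 equiv), −78 °C; then 12 (2 equiv), DMAP (cat.), −78 → 0 °C
Reagents that add atoms: 2-(phenylsulfonyl)-3-phenyloxaziridine, O=S(=O)(N1OC1c1ccccc1)c1ccccc1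
Why: Davis enolate hydroxylation with in situ O-acylation: C3 is the only enolisable carbon, the oxaziridine approaches the enolate anti to both the adjacent side chain and the epoxide oxygen to give the trans (3S) alkoxide, and the acid chloride traps it as the ester, which is also the thermodynamically preferred diequatorial isomer.

**Step 7**
Reactants: 15 [(1S,3S,4S,6S)-4-(3,3-dimethoxyprop-1-en-2-yl)-1-methyl-2-oxo-7-oxabicyclo[4.1.0]heptan-3-yl] 3-methylbutanoate
Product: 17 [(1S,3S,4R,6S)-4-[(2R)-2-formyloxiran-2-yl]-1-methyl-2-oxo-7-oxabicyclo[4.1.0]heptan-3-yl] 3-methylbutanoate, via enal 16 (not isolated)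
Conditions: pyridinium p-toluenesulfonate (10 mol %), acetone/H2O, rt, evaporate; then 9-amino(9-deoxy)epiquinine·(R)-TRIP salt (10 mol %; TRIP = 3,3′-bis(2,4,6-triisopropylphenyl)-1,1′-binaphthyl-2,2′-diyl hydrogen phosphate), 50 % aq. H2O2 (3 equiv), THF, 40 °C
Reagents that add atoms: water, O; hydrogen peroxide, OO
Why: Acetal hydrolysis followed by iminium-catalysed asymmetric epoxidation of an α-branched enal: the cinchona primary amine forms the iminium ion, hydrogen peroxide adds to the terminal CH2, and the enamine closes onto the O–O bond from the face fixed by the amine/chiral phosphate ion pair, so the quaternary epoxide carbon is set (2R) by the catalyst (the quinidine-derived pseudo-enantiomer with (S)-TRIP is the alternative if the sense is opposite), while the hindered ring ketone stays out of the catalysis.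

**Step 8**
Reactants: 17 [(1S,3S,4R,6S)-4-[(2R)-2-formyloxiran-2-yl]-1-methyl-2-oxo-7-oxabicyclo[4.1.0]heptan-3-yl] 3-methylbutanoate; 18 2-methylbut-1-en-3-yne
Product: 21 [(1S,3S,4R,6S)-4-[(2R)-2-[(2E)-1-hydroxy-4-methylpenta-2,4-dien-1-yl]oxiran-2-yl]-1-methyl-2-oxo-7-oxabicyclo[4.1.0]heptan-3-yl] 3-methylbutanoate (both carbinol epimers), via alkenylzirconocene chloride 19 (not isolated), via alkenyl(methyl)zinc 20 (not isolated)
Conditions: 18, Cp2Zr(H)Cl (1.2 equiv), CH2Cl2, rt; Me2Zn (1.2 equiv), −65 °C; then 17, −65 → 0 °C; aq. NH4Cl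
Reagents that add atoms: none
Why: Hydrozirconation of the terminal alkyne (syn, anti-Markovnikov, giving the E-dienyl metal), zirconium-to-zinc transmetalation and 1,2-addition: the alkenylzinc adds to the aldehyde but not to the hindered ring ketone or the ester, and the unselective new carbinol centre is removed in step 9.

**Step 9**
Reactants: 21 [(1S,3S,4R,6S)-4-[(2R)-2-[(2E)-1-hydroxy-4-methylpenta-2,4-dien-1-yl]oxiran-2-yl]-1-methyl-2-oxo-7-oxabicyclo[4.1.0]heptan-3-yl] 3-methylbutanoate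
Product: 22 [(1S,3S,4R,6S)-1-methyl-4-[(2R)-2-[(2E)-4-methylpenta-2,4-dienoyl]oxiran-2-yl]-2-oxo-7-oxabicyclo[4.1.0]heptan-3-yl] 3-methylbutanoate
Conditions: Dess–Martin periodinane, CH2Cl2, 0 °C → rt
Reagents that add atoms: none
Why: Dess–Martin oxidation of the allylic alcohol gives the E-dienone under near-neutral conditions that keep both epoxides and the α-acyloxy ketone intact.

**Step 10**
Reactants: 22 [(1S,3S,4R,6S)-1-methyl-4-[(2R)-2-[(2E)-4-methylpenta-2,4-dienoyl]oxiran-2-yl]-2-oxo-7-oxabicyclo[4.1.0]heptan-3-yl] 3-methylbutanoate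
Product: 24 [(1S,3S,4R,6S)-4-[(2R)-2-[(2E)-4-hydroperoxy-4-methylpent-2-enoyl]oxiran-2-yl]-1-methyl-2-oxo-7-oxabicyclo[4.1.0]heptan-3-yl] 3-methylbutanoate, via triethylsilyl peroxide 23 (not isolated)
Conditions: Co(thd)2 (5 mol %; thd = 2,2,6,6-tetramethylheptane-3,5-dionate), O2 (1 atm), Et3SiH (2 equiv), ClCH2CH2Cl, rt; then HF·pyridine, THF, 0 °C
Reagents that add atoms: dioxygen, O=O
Why: Isayama–Mukaiyama cobalt-catalysed hydrosilylperoxidation (metal-hydride hydrogen-atom transfer): the cobalt hydride gives H• to the terminal CH2 of the diene, O2 traps the tertiary end of the allylic radical so that the E-enone stays conjugated, and fluoride cleaves the silyl peroxide to the hydroperoxide; no stereocentre is formed.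

**Compound list**

1 | 3-oxocyclobutane-1-carboxylic acid | O=C1CC(C1)C(=O)O | starting material
2 | 2-bromo-3,3-dimethoxyprop-1-ene | C=C(Br)C(OC)OC | starting material
3 | 1,3-dioxoisoindolin-2-yl 3-oxocyclobutane-1-carboxylate | O=C1CC(C1)C(=O)ON1C(=O)c2ccccc2C1=O | intermediate
4 | (3,3-dimethoxyprop-1-en-2-yl)lithium | [Li]C(=C)C(OC)OC | intermediate
5 | chloro(3,3-dimethoxyprop-1-en-2-yl)zinc | Cl[Zn]C(=C)C(OC)OC | intermediate
6 | 3-(3,3-dimethoxyprop-1-en-2-yl)cyclobutan-1-one | O=C1CC(C1)C(=C)C(OC)OC | intermediate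
7 | propyne | CC#C | starting material
8 | (5R)-5-(3,3-dimethoxyprop-1-en-2-yl)-2-methylcyclohex-2-en-1-one | CC1=CC[C@H](CC1=O)C(=C)C(OC)OC | intermediate
9 | (1R,5R)-5-(3,3-dimethoxyprop-1-en-2-yl)-2-methylcyclohex-2-en-1-ol | CC1=CC[C@H](C[C@H]1O)C(=C)C(OC)OC | intermediate
10 | (1R,2R,4S,6S)-4-(3,3-dimethoxyprop-1-en-2-yl)-1-methyl-7-oxabicyclo[4.1.0]heptan-2-ol | C1[C@@H](O)[C@@]2(C)O[C@H]2C[C@H]1C(=C)C(OC)OC | intermediate
11 | (1S,4R,6S)-4-(3,3-dimethoxyprop-1-en-2-yl)-1-methyl-7-oxabicyclo[4.1.0]heptan-2-one | C1C(=O)[C@@]2(C)O[C@H]2C[C@H]1C(=C)C(OC)OC | intermediate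
12 | 3-methylbutanoyl chloride | CC(C)CC(Cl)=O | starting material
13 | potassium (1S,4R,6S)-4-(3,3-dimethoxyprop-1-en-2-yl)-1-methyl-7-oxabicyclo[4.1.0]hept-2-en-2-olate | C1=C([O-])[C@@]2(C)O[C@H]2C[C@H]1C(=C)C(OC)OC.[K+] | intermediate
14 | potassium (1S,3S,4S,6S)-4-(3,3-dimethoxyprop-1-en-2-yl)-1-methyl-2-oxo-7-oxabicyclo[4.1.0]heptan-3-olate | [K+].[O-][C@@H]1C(=O)[C@@]2(C)O[C@H]2C[C@H]1C(=C)C(OC)OC | intermediate
15 | [(1S,3S,4S,6S)-4-(3,3-dimethoxyprop-1-en-2-yl)-1-methyl-2-oxo-7-oxabicyclo[4.1.0]heptan-3-yl] 3-methylbutanoate | CC(C)CC(=O)O[C@@H]1C(=O)[C@@]2(C)O[C@H]2C[C@H]1C(=C)C(OC)OC | intermediate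
16 | [(1S,3S,4S,6S)-1-methyl-2-oxo-4-(3-oxoprop-1-en-2-yl)-7-oxabicyclo[4.1.0]heptan-3-yl] 3-methylbutanoate | CC(C)CC(=O)O[C@@H]1C(=O)[C@@]2(C)O[C@H]2C[C@H]1C(=C)C=O | intermediate
17 | [(1S,3S,4R,6S)-4-[(2R)-2-formyloxiran-2-yl]-1-methyl-2-oxo-7-oxabicyclo[4.1.0]heptan-3-yl] 3-methylbutanoate | CC(C)CC(=O)O[C@@H]1C(=O)[C@@]2(C)O[C@H]2C[C@H]1[C@]1(C=O)CO1 | intermediate
18 | 2-methylbut-1-en-3-yne | C=C(C)C#C | starting material
19 | chlorobis(cyclopentadienyl)[(1E)-3-methylbuta-1,3-dien-1-yl]zirconium | C=C(C)/C=C/[Zr](Cl)(C1C=CC=C1)C1C=CC=C1 | intermediate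
20 | methyl[(1E)-3-methylbuta-1,3-dien-1-yl]zinc | C=C(C)/C=C/[Zn]C | intermediate
21 | [(1S,3S,4R,6S)-4-[(2R)-2-[(2E)-1-hydroxy-4-methylpenta-2,4-dien-1-yl]oxiran-2-yl]-1-methyl-2-oxo-7-oxabicyclo[4.1.0]heptan-3-yl] 3-methylbutanoate (carbinol epimers) | CC(C)CC(=O)O[C@@H]1C(=O)[C@@]2(C)O[C@H]2C[C@H]1[C@]1(C(O)/C=C/C(C)=C)CO1 | intermediate
22 | [(1S,3S,4R,6S)-1-methyl-4-[(2R)-2-[(2E)-4-methylpenta-2,4-dienoyl]oxiran-2-yl]-2-oxo-7-oxabicyclo[4.1.0]heptan-3-yl] 3-methylbutanoate | CC(C)CC(=O)O[C@@H]1C(=O)[C@@]2(C)O[C@H]2C[C@H]1[C@]1(C(=O)/C=C/C(C)=C)CO1 | intermediate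
23 | [(1S,3S,4R,6S)-1-methyl-4-[(2R)-2-[(2E)-4-methyl-4-(triethylsilylperoxy)pent-2-enoyl]oxiran-2-yl]-2-oxo-7-oxabicyclo[4.1.0]heptan-3-yl] 3-methylbutanoate | CC(C)CC(=O)O[C@@H]1C(=O)[C@@]2(C)O[C@H]2C[C@H]1[C@]1(C(=O)/C=C/C(C)(C)OO[Si](CC)(CC)CC)CO1 | intermediate
24 | [(1S,3S,4R,6S)-4-[(2R)-2-[(2E)-4-hydroperoxy-4-methylpent-2-enoyl]oxiran-2-yl]-1-methyl-2-oxo-7-oxabicyclo[4.1.0]heptan-3-yl] 3-methylbutanoate (CNP0131119.1) | CC(C)CC(=O)O[C@@H]1C(=O)[C@@]2(C)O[C@H]2C[C@H]1[C@]1(C(=O)/C=C/C(C)(C)OO)CO1 | target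

**Totals**

Total step count: 10. Longest linear sequence: 10 steps (1 → 24); compounds 2, 7, 12 and 18 are bought and enter directly.

**Steps most likely to fail, with fallbacks**

Step 2 (the proposed new ring expansion). Possible failures are oligomerisation of the terminal alkyne, the wrong regiochemistry (3-methyl enone), ionisation of the allylic acetal by zerovalent nickel, or low enantioselectivity. The fallback uses only known chemistry, sets out from 2 and comes back to the route at 8. Bromine–lithium exchange of 2 (n-BuLi, THF, −78 °C) and trapping with 2-isopropoxy-4,4,5,5-tetramethyl-1,3,2-dioxaborolane gives the alkenyl pinacol boronate F1. Hayashi–Miyaura rhodium-catalysed asymmetric 1,4-addition of F1 ([Rh(acac)(C2H4)2], (R)-BINAP, aq. K3PO4, dioxane, 60 °C) to racemic 6-methylcyclohex-2-en-1-one F2 gives the (3R)-ketone F3 as both C6 epimers. Thermodynamic enol silylation (Me3SiCl, Et3N, DMF, 80 °C) gives the more substituted silyl enol ether F4, and Saegusa–Ito dehydrogenation (Pd(OAc)2, MeCN) gives 8.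

Step 7 (quaternary epoxide under catalyst control). Possible failures are a mismatched pairing with the chiral substrate or slow iminium formation from the hindered enal, giving a poor ratio at the new centre. The fallback sets out from 15 and comes back at 17. The enal 16 is isolated after the acetal hydrolysis, and NaBH(OAc)3 (CH2Cl2, AcOH) reduces only the aldehyde to the 2-substituted allyl alcohol F5. Sharpless asymmetric epoxidation (Ti(Oi-Pr)4, L-(+)-diethyl tartrate, t-BuOOH, 4 Å MS, CH2Cl2, −20 °C) gives the (2S)-epoxy alcohol F6 under reagent control, which has the same spatial arrangement as the (2R)-aldehyde. Dess–Martin oxidation gives 17.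

Step 10 (late radical hydroperoxidation). Possible failures are hydrogen-atom transfer to the enone, O2 capture at the carbon next to the ketone, or cobalt-induced loss of the peroxide. The fallback sets out from 17 and comes back at 24. In parallel, 2-methylbut-3-en-2-ol F7 is perhydrolysed (50 % H2O2, cat. H2SO4, 0 °C) to 3-hydroperoxy-3-methylbut-1-ene F8, which is masked with 2-methoxypropene (pyridinium p-toluenesulfonate cat.) as the peroxyketal F9. Aldehyde 17 is treated with CH2=CHMgBr/ZnCl2 (THF, −78 → 0 °C) to give the vinyl carbinol F10, and Dess–Martin oxidation gives the vinyl ketone F11. Cross-metathesis of F11 with F9 (second-generation Hoveyda–Grubbs catalyst, CH2Cl2, 40 °C) gives the E-enone peroxyketal F12, and AcOH/THF/H2O releases 24.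

**Further compounds**

F1 | step 2 | 2-(3,3-dimethoxyprop-1-en-2-yl)-4,4,5,5-tetramethyl-1,3,2-dioxaborolane | C=C(B1OC(C)(C)C(C)(C)O1)C(OC)OC
F2 | step 2 | 6-methylcyclohex-2-en-1-one (racemic) | CC1CCC=CC1=O
F3 | step 2 | (3R)-3-(3,3-dimethoxyprop-1-en-2-yl)-6-methylcyclohexan-1-one (C6 epimers) | CC1CC[C@H](CC1=O)C(=C)C(OC)OC
F4 | step 2 | {[(5R)-5-(3,3-dimethoxyprop-1-en-2-yl)-2-methylcyclohex-1-en-1-yl]oxy}trimethylsilane | CC1=C(O[Si](C)(C)C)C[C@@H](CC1)C(=C)C(OC)OC
F5 | step 7 | [(1S,3S,4S,6S)-4-(3-hydroxyprop-1-en-2-yl)-1-methyl-2-oxo-7-oxabicyclo[4.1.0]heptan-3-yl] 3-methylbutanoate | CC(C)CC(=O)O[C@@H]1C(=O)[C@@]2(C)O[C@H]2C[C@H]1C(=C)CO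
F6 | step 7 | [(1S,3S,4R,6S)-4-[(2S)-2-(hydroxymethyl)oxiran-2-yl]-1-methyl-2-oxo-7-oxabicyclo[4.1.0]heptan-3-yl] 3-methylbutanoate | CC(C)CC(=O)O[C@@H]1C(=O)[C@@]2(C)O[C@H]2C[C@H]1[C@]1(CO)CO1
F7 | step 10 | 2-methylbut-3-en-2-ol | CC(C)(O)C=C
F8 | step 10 | 3-hydroperoxy-3-methylbut-1-ene | CC(C)(OO)C=C
F9 | step 10 | 3-[(2-methoxypropan-2-yl)peroxy]-3-methylbut-1-ene | COC(C)(C)OOC(C)(C)C=C
F10 | step 10 | [(1S,3S,4R,6S)-4-[(2R)-2-(1-hydroxyprop-2-en-1-yl)oxiran-2-yl]-1-methyl-2-oxo-7-oxabicyclo[4.1.0]heptan-3-yl] 3-methylbutanoate (carbinol epimers) | CC(C)CC(=O)O[C@@H]1C(=O)[C@@]2(C)O[C@H]2C[C@H]1[C@]1(C(O)C=C)CO1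
F11 | step 10 | [(1S,3S,4R,6S)-4-[(2R)-2-acryloyloxiran-2-yl]-1-methyl-2-oxo-7-oxabicyclo[4.1.0]heptan-3-yl] 3-methylbutanoate | CC(C)CC(=O)O[C@@H]1C(=O)[C@@]2(C)O[C@H]2C[C@H]1[C@]1(C(=O)C=C)CO1
F12 | step 10 | [(1S,3S,4R,6S)-4-[(2R)-2-{(2E)-4-[(2-methoxypropan-2-yl)peroxy]-4-methylpent-2-enoyl}oxiran-2-yl]-1-methyl-2-oxo-7-oxabicyclo[4.1.0]heptan-3-yl] 3-methylbutanoate | CC(C)CC(=O)O[C@@H]1C(=O)[C@@]2(C)O[C@H]2C[C@H]1[C@]1(C(=O)/C=C/C(C)(C)OOC(C)(C)OC)CO1
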